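**Plan**

1. Numbering follows andrographolide (ent-labdane; C19 = CH2OH carbon on C4, C17 = exocyclic CH2; α = face of the C10 methyl). Cuts: C12=C13 (aldol condensation with an (S)-lactone), C8=C17 (methylenation), then the C4–C5 bond of ring A.
2. Enabling feature: ring A carries C3–OH next to the quaternary C4 that bears C19. At the aldehyde level the array C3(OH)–C4–C19HO is what a 2,3-epoxy alcohol gives by a 1,2-shift, so ring A can arise by contraction of a seven-membered ring C5–C19–C4–C3–C2–C1–C10 fused to ring B.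
3. Further cuts: C3=C4 of that ring (ring-closing metathesis), C9–C11 and C10–C1 (enolate alkylation and conjugate addition on a cyclohexenone), C19–C4 (Grignard addition), and ring B itself (Diels–Alder).
4. Forward order: ring B, C19 carbinol, C10 and C9 substituents, seven-membered ring, epoxide, contraction to ring A, exocyclic methylene, butenolide.
5. Stereochemistry: C5 from the catalytic Diels–Alder reaction; C19 (Felkin–Anh) and C10 (anti addition) from C5; C9 by equilibration; C3 from epoxidation anti to the C19 silyl ether; C4 by invertive, antiperiplanar migration of C5; C14 from (S)-3-hydroxy-γ-butyrolactone; the 12,13-alkene from E1cB elimination.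

Key step: step 8

Assumption: the (S)-configured oxazaborolidinium catalyst is taken to give the (1S) adduct in step 2; if its sense of induction is the opposite, its enantiomer is used and nothing else changes.

Step 1
Reactants: 1 (3E)-pent-3-en-2-one
Product: 2 triisopropyl[(3E)-penta-1,3-dien-2-yloxy]silane
Conditions: TIPSOTf, Et3N, Et2O, 0 °C
Reagents that add atoms: triisopropylsilyl trifluoromethanesulfonate, CC(C)[Si](C(C)C)(C(C)C)OS(=O)(=O)C(F)(F)F
Why: Silyl triflate–amine enolization of the methyl ketone (silyl dienol ether formation) should give the cross-conjugated 2-silyloxy diene with the E alkene untouched; the bulky silyl group is chosen to survive the acidic Diels–Alder catalyst.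

Step 2
Reactants: 2 triisopropyl[(3E)-penta-1,3-dien-2-yloxy]silane; 3 acrolein
Product: 4 (1S,2R)-2-methyl-4-[(triisopropylsilyl)oxy]cyclohex-3-ene-1-carbaldehyde
Conditions: (S)-o-tolyl-CBS oxazaborolidine·Tf2NH (10 mol%), CH2Cl2, −78 °C
Reagents that add atoms: none
Why: Catalytic enantioselective Diels–Alder reaction of a 2-silyloxy diene with an enal (chiral oxazaborolidinium Lewis acid): the CH2 terminus of 2 should bond to the β-carbon of acrolein, the endo transition state puts formyl and methyl cis, and the catalyst selects the face that gives the (1S) centre, the future C5.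

Step 3
Reactants: 4 (1S,2R)-2-methyl-4-[(triisopropylsilyl)oxy]cyclohex-3-ene-1-carbaldehyde
Product: 6 tert-butyl({(1R)-2-methyl-1-[(1S,2S)-2-methyl-4-[(triisopropylsilyl)oxy]cyclohex-3-en-1-yl]prop-2-en-1-yl}oxy)dimethylsilane, via bromomagnesium alkoxide 5 (not isolated)
Conditions: CH2=C(CH3)MgBr, THF, −78 °C; then TBSOTf, −78 → 0 °C
Reagents that add atoms: isopropenylmagnesium bromide, C=C(C)[Mg]Br; tert-butyldimethylsilyl trifluoromethanesulfonate, CC(C)(C)[Si](C)(C)OS(=O)(=O)C(F)(F)F
Why: Grignard 1,2-addition under Felkin–Anh control (attack anti to the branched ring carbon next to the formyl-bearing centre) should give mainly the (R)-carbinol at C19, which is silylated in the same flask; any minor C19 epimer is removed by chromatography.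

Step 4
Reactants: 6 silyl enol ether with the C19 tert-butyldimethylsilyl ether
Product: 7 (4S)-4-[(1R)-1-[(tert-butyldimethylsilyl)oxy]-2-methylprop-2-en-1-yl]-3-methylcyclohex-2-en-1-one
Conditions: Pd(OAc)2 (10 mol%), O2 (1 atm), DMSO, 60 °C
Reagents that add atoms: none
Why: Saegusa–Ito oxidation of the regiodefined silyl enol ether (palladium enolate, then β-hydride elimination of the hydrogen on the methyl-bearing carbon) should place the enone double bond at C9=C10 and remove the now superfluous stereocentre while C5 is untouched.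

Step 5
Reactants: 7 (4S)-4-[(1R)-1-[(tert-butyldimethylsilyl)oxy]-2-methylprop-2-en-1-yl]-3-methylcyclohex-2-en-1-one
Product: 10 tert-butyl 2-[(1S,2R,3S)-2-(but-3-en-1-yl)-3-[(1R)-1-[(tert-butyldimethylsilyl)oxy]-2-methylprop-2-en-1-yl]-2-methyl-6-oxocyclohexyl]acetate, via lithium enolate 8 (not isolated), via C9-epimeric keto ester 9 (not isolated)
Conditions: (CH2=CHCH2CH2)2CuLi, Et2O–THF, −78 → −30 °C; then BrCH2CO2t-Bu, HMPA, −78 → 0 °C; work-up; then DBU, toluene, 60 °C
Reagents that add atoms: lithium di(but-3-en-1-yl)cuprate, [Li+].C=CCC[Cu-]CCC=C; tert-butyl bromoacetate, CC(C)(C)OC(=O)CBr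
Why: Gilman cuprate conjugate addition with enolate alkylation in the same flask (three-component coupling): the butenyl group should add to C10 anti to the large C5 substituent and set the quaternary centre, the regiodefined enolate is alkylated at C9, and DBU should equilibrate the kinetic epimer to the equatorial one (side chain cis to the C10 methyl), any remainder being recycled.

Step 6
Reactants: 10 monocyclic keto ester with butenyl and 2-methylallyl silyl ether arms
Product: 11 tert-butyl 2-[(1S,4aS,5R,9aR)-5-[(tert-butyldimethylsilyl)oxy]-6,9a-dimethyl-2-oxo-2,3,4,4a,5,8,9,9a-octahydro-1H-benzo[7]annulen-1-yl]acetate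
Conditions: second-generation Hoveyda–Grubbs catalyst (10 mol%), toluene (0.002 M), 80 °C
Reagents that add atoms: none
Why: Ring-closing metathesis between the butenyl terminus and the 1,1-disubstituted alkene should close the seven-membered ring C5–C19–C4–C3–C2–C1–C10 with a C3=C4 trisubstituted alkene; the trans arrangement of the two arms on ring B gives the trans ring fusion.

Step 7
Reactants: 11 trans-fused cycloheptene with the C19 silyl ether
Product: 12 tert-butyl 2-[(1S,4aS,5R,6R,7R,9aR)-5-[(tert-butyldimethylsilyl)oxy]-6,7-epoxy-6,9a-dimethyl-2-oxodecahydro-1H-benzo[7]annulen-1-yl]acetate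
Conditions: DMDO, acetone, 0 °C
Reagents that add atoms: dimethyldioxirane, CC1(C)OO1
Why: Dioxirane epoxidation without hydrogen-bond direction should deliver oxygen anti to the bulky allylic silyloxy group, which is also the convex face of the chair-like cycloheptene (the face of the C10 methyl), giving the trans epoxy silyl ether and fixing C3.

Step 8
Reactants: 12 trans-2,3-epoxy silyl ether (C3–C4 epoxide, C19 silyl ether)
Product: 14 tert-butyl 3α,19-dihydroxy-8-oxo-13,14,15,16,17-pentanor-ent-labdan-12-oate, via β-hydroxy aldehyde 13 (not isolated)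
Conditions: BF3·OEt2, CH2Cl2, −78 °C; aq. NaHCO3; then NaBH(OAc)3, AcOH, MeCN, 0 °C
Reagents that add atoms: none
Why: BF3 binds the epoxide oxygen of 12 and, as the C4–O bond ionizes, the ring bond C19–C5 that lies antiperiplanar to it shifts from C19 to C4 while the silyloxy oxygen on C19 becomes the aldehyde carbonyl (the silyl group leaves as the fluorosilane), so the seven-membered carbocycle contracts to ring A; the retro-aldol-prone β-hydroxy aldehyde 13 is reduced at once by hydroxyl-directed NaBH(OAc)3 delivery, which should spare the C8 ketone. The closest known reaction type is the stereospecific Lewis-acid 1,2-rearrangement of 2,3-epoxy alcohol silyl ethers (semipinacol or Suzuki–Tsuchihashi rearrangement), of which ring-contracting cases on cyclic substrates are known. Ring A is closed by a suprafacial 1,2-alkyl shift through a three-centre transition state (a ring contraction, not an end-on exo or endo cyclization), and no other ring is formed. C4 is set by inversion at the epoxide carbon, C5 entering anti to the departing oxygen so that C19 ends axial and cis to the C10 methyl; C3 keeps its C–O bond and the configuration given by the epoxidation; C5 migrates with retention, which carries the trans ring fusion into the decalin. The step needs shift of C5 in preference to the hydride on C3 (Meinwald ketone), the hydride on C19 and proton loss from C18: the donor oxygen on C19 makes the carbinol-side shift the most electron-rich one, the trans ring fusion holds the seven-membered ring in the chair-like form with C19–C5 anti to C4–O, and in the only other accessible (boat-like) form the group anti to C4–O is the silyloxy group, which cannot migrate.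

Step 9
Reactants: 14 tert-butyl 3α,19-dihydroxy-8-oxo-13,14,15,16,17-pentanor-ent-labdan-12-oate
Product: 15 tert-butyl 3α,19-(isopropylidenedioxy)-8-oxo-13,14,15,16,17-pentanor-ent-labdan-12-oate
Conditions: 2-methoxypropene, PPTS (cat.), CH2Cl2, 0 °C
Reagents that add atoms: 2-methoxypropene, C=C(C)OC
Why: Acetal formation: the 1,3-diol (equatorial C3–OH, axial C19H2OH) should close to the six-membered isopropylidene acetal, and the enol ether reagent avoids ketalization of the C8 ketone.

Step 10
Reactants: 15 acetonide-protected 8-keto ester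
Product: 16 tert-butyl 3α,19-(isopropylidenedioxy)-13,14,15,16-tetranor-ent-labd-8(17)-en-12-oate
Conditions: Ph3PCH3Br, KOt-Bu, THF, 0 → 40 °C
Reagents that add atoms: methyltriphenylphosphonium bromide, C[P+](c1ccccc1)(c1ccccc1)c1ccccc1.[Br-]
Why: Wittig methylenation of the C8 ketone installs the exocyclic C8=C17 alkene; C9 already holds its thermodynamic (equatorial) configuration, so the basic ylide should not erode it, and the tert-butyl ester is too hindered to react.

Step 11
Reactants: 16 exocyclic alkene tert-butyl ester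
Product: 17 3α,19-(isopropylidenedioxy)-13,14,15,16-tetranor-ent-labd-8(17)-en-12-al
Conditions: i-Bu2AlH, CH2Cl2, −78 °C; aq. potassium sodium tartrate
Reagents that add atoms: none
Why: Partial reduction of the ester by i-Bu2AlH at low temperature (stable tetrahedral aluminium hemiacetal) should release the C12 aldehyde on work-up without touching the acetal or the alkene.

Step 12
Reactants: 18 (4S)-4-hydroxyoxolan-2-one
Product: 19 (4S)-4-[(triethylsilyl)oxy]oxolan-2-one
Conditions: Et3SiCl, imidazole, CH2Cl2, 0 °C
Reagents that add atoms: chlorotriethylsilane, CC[Si](CC)(CC)Cl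
Why: Standard silylation of the secondary alcohol; the (S) centre becomes C14, and a silyl ether is a poor leaving group, which suppresses β-elimination from the lactone enolate in the next step.

Step 13
Reactants: 19 (4S)-4-[(triethylsilyl)oxy]oxolan-2-one; 17 C12 aldehyde
Product: 21 12-hydroxy-12,13-dihydro-3,19-O-isopropylidene-14-O-(triethylsilyl)andrographolide (C13 chain trans to C14–O; both C12 epimers), via lithium lactone enolate 20 (not isolated)
Conditions: LiN(i-Pr)2, THF, −78 °C; then 17, −78 °C; H2O
Reagents that add atoms: none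
Why: Aldol addition of the lactone lithium enolate to the aldehyde forms the C12–C13 bond; attack anti to the silyloxy group is expected to put the new chain trans to C14–O, and both C12 carbinol epimers are carried on.

Step 14
Reactants: 21 aldol adduct
Product: 23 3,19-O-isopropylidene-14-O-(triethylsilyl)andrographolide, via C12 methanesulfonate 22 (not isolated)
Conditions: MsCl, Et3N, CH2Cl2, 0 °C; then DBU, 23 °C
Reagents that add atoms: none
Why: Mesylation and E1cB elimination through the lactone enolate should give the conjugated exocyclic alkene with the usually preferred E geometry (C11 anti to the lactone carbonyl); the silyl ether at C14 is a far poorer leaving group than mesylate, so the endocyclic butenolide should not form.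

Step 15
Reactants: 23 3,19-O-isopropylidene-14-O-(triethylsilyl)andrographolide
Product: 24 andrographolide
Conditions: AcOH–H2O–THF (3:1:1), 23 °C
Reagents that add atoms: none
Why: Mild acid hydrolysis should remove the isopropylidene acetal and the triethylsilyl ether in one operation under conditions that the allylic C14 alcohol and the exocyclic alkenes are expected to survive.

**Compound list**

1 | (3E)-pent-3-en-2-one | C/C=C/C(C)=O | starting material
2 | triisopropyl[(3E)-penta-1,3-dien-2-yloxy]silane | C=C(O[Si](C(C)C)(C(C)C)C(C)C)/C=C/C | intermediate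
3 | acrolein (prop-2-enal) | C=CC=O | starting material
4 | (1S,2R)-2-methyl-4-[(triisopropylsilyl)oxy]cyclohex-3-ene-1-carbaldehyde (formyl and methyl cis) | CC(C)[Si](C(C)C)(C(C)C)OC1=C[C@@H](C)[C@@H](C=O)CC1 | intermediate
5 | bromomagnesium (1R)-2-methyl-1-[(1S,2S)-2-methyl-4-[(triisopropylsilyl)oxy]cyclohex-3-en-1-yl]prop-2-en-1-olate | CC(C)[Si](C(C)C)(C(C)C)OC1=C[C@@H](C)[C@@H]([C@@H]([O-])C(C)=C)CC1.[Mg+2].[Br-] | intermediate (not isolated)
6 | tert-butyl({(1R)-2-methyl-1-[(1S,2S)-2-methyl-4-[(triisopropylsilyl)oxy]cyclohex-3-en-1-yl]prop-2-en-1-yl}oxy)dimethylsilane | CC(C)[Si](C(C)C)(C(C)C)OC1=C[C@@H](C)[C@@H]([C@@H](O[Si](C)(C)C(C)(C)C)C(C)=C)CC1 | intermediate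
7 | (4S)-4-[(1R)-1-[(tert-butyldimethylsilyl)oxy]-2-methylprop-2-en-1-yl]-3-methylcyclohex-2-en-1-one | O=C1CC[C@H]([C@@H](O[Si](C)(C)C(C)(C)C)C(C)=C)C(C)=C1 | intermediate
8 | lithium (3R,4S)-3-(but-3-en-1-yl)-4-[(1R)-1-[(tert-butyldimethylsilyl)oxy]-2-methylprop-2-en-1-yl]-3-methylcyclohex-1-en-1-olate | [Li+].[O-]C1=C[C@](C)(CCC=C)[C@@H]([C@@H](O[Si](C)(C)C(C)(C)C)C(C)=C)CC1 | intermediate (not isolated)
9 | tert-butyl 2-[(1R,2R,3S)-2-(but-3-en-1-yl)-3-[(1R)-1-[(tert-butyldimethylsilyl)oxy]-2-methylprop-2-en-1-yl]-2-methyl-6-oxocyclohexyl]acetate (C9 epimer of 10, side chain trans to the C10 methyl) | O=C1CC[C@H]([C@@H](O[Si](C)(C)C(C)(C)C)C(C)=C)[C@@](C)(CCC=C)[C@H]1CC(=O)OC(C)(C)C | intermediate (not isolated)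
10 | tert-butyl 2-[(1S,2R,3S)-2-(but-3-en-1-yl)-3-[(1R)-1-[(tert-butyldimethylsilyl)oxy]-2-methylprop-2-en-1-yl]-2-methyl-6-oxocyclohexyl]acetate | O=C1CC[C@H]([C@@H](O[Si](C)(C)C(C)(C)C)C(C)=C)[C@@](C)(CCC=C)[C@@H]1CC(=O)OC(C)(C)C | intermediate
11 | tert-butyl 2-[(1S,4aS,5R,9aR)-5-[(tert-butyldimethylsilyl)oxy]-6,9a-dimethyl-2-oxo-2,3,4,4a,5,8,9,9a-octahydro-1H-benzo[7]annulen-1-yl]acetate (trans-fused) | O=C1CC[C@@H]2[C@@H](O[Si](C)(C)C(C)(C)C)C(C)=CCC[C@@]2(C)[C@@H]1CC(=O)OC(C)(C)C | intermediate
12 | tert-butyl 2-[(1S,4aS,5R,6R,7R,9aR)-5-[(tert-butyldimethylsilyl)oxy]-6,7-epoxy-6,9a-dimethyl-2-oxodecahydro-1H-benzo[7]annulen-1-yl]acetate (epoxide trans to the silyloxy group, on the face of the 9a-methyl) | O=C1CC[C@@H]2[C@@H](O[Si](C)(C)C(C)(C)C)[C@]3(C)O[C@@H]3CC[C@@]2(C)[C@@H]1CC(=O)OC(C)(C)C | intermediate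
13 | tert-butyl 3α-hydroxy-8,19-dioxo-13,14,15,16,17-pentanor-ent-labdan-12-oate (5β-H, 9β-H, 10α-CH3, C19 formyl α on C4) | O=C1CC[C@@H]2[C@](C)(C=O)[C@H](O)CC[C@@]2(C)[C@@H]1CC(=O)OC(C)(C)C | intermediate (not isolated)
14 | tert-butyl 3α,19-dihydroxy-8-oxo-13,14,15,16,17-pentanor-ent-labdan-12-oate | O=C1CC[C@@H]2[C@](C)(CO)[C@H](O)CC[C@@]2(C)[C@@H]1CC(=O)OC(C)(C)C | intermediate
15 | tert-butyl 3α,19-(isopropylidenedioxy)-8-oxo-13,14,15,16,17-pentanor-ent-labdan-12-oate | O=C1CC[C@@H]2[C@]3(C)COC(C)(C)O[C@@H]3CC[C@@]2(C)[C@@H]1CC(=O)OC(C)(C)C | intermediate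
16 | tert-butyl 3α,19-(isopropylidenedioxy)-13,14,15,16-tetranor-ent-labd-8(17)-en-12-oate | C=C1CC[C@@H]2[C@]3(C)COC(C)(C)O[C@@H]3CC[C@@]2(C)[C@@H]1CC(=O)OC(C)(C)C | intermediate
17 | 3α,19-(isopropylidenedioxy)-13,14,15,16-tetranor-ent-labd-8(17)-en-12-al | C=C1CC[C@@H]2[C@]3(C)COC(C)(C)O[C@@H]3CC[C@@]2(C)[C@@H]1CC=O | intermediate
18 | (4S)-4-hydroxyoxolan-2-one [(S)-3-hydroxy-γ-butyrolactone] | O=C1C[C@H](O)CO1 | starting material
19 | (4S)-4-[(triethylsilyl)oxy]oxolan-2-one | O=C1C[C@H](O[Si](CC)(CC)CC)CO1 | intermediate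
20 | lithium (4S)-4-[(triethylsilyl)oxy]-4,5-dihydrofuran-2-olate | [Li+].[O-]C1=C[C@H](O[Si](CC)(CC)CC)CO1 | intermediate (not isolated)
21 | 12-hydroxy-12,13-dihydro-3,19-O-isopropylidene-14-O-(triethylsilyl)andrographolide (C13 chain trans to C14–O; both C12 epimers) | C=C1CC[C@@H]2[C@]3(C)COC(C)(C)O[C@@H]3CC[C@@]2(C)[C@@H]1CC(O)[C@@H]1C(=O)OC[C@H]1O[Si](CC)(CC)CC | intermediate
22 | 12-O-methanesulfonate of 21 | C=C1CC[C@@H]2[C@]3(C)COC(C)(C)O[C@@H]3CC[C@@]2(C)[C@@H]1CC(OS(C)(=O)=O)[C@@H]1C(=O)OC[C@H]1O[Si](CC)(CC)CC | intermediate (not isolated)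
23 | 3,19-O-isopropylidene-14-O-(triethylsilyl)andrographolide | C=C1CC[C@@H]2[C@]3(C)COC(C)(C)O[C@@H]3CC[C@@]2(C)[C@@H]1C/C=C1/C(=O)OC[C@H]1O[Si](CC)(CC)CC | intermediate
24 | andrographolide | C=C1CC[C@@H]2[C@](C)(CO)[C@H](O)CC[C@@]2(C)[C@@H]1C/C=C1/C(=O)OC[C@H]1O | target

**Step count and risks**

Total steps: 15. Longest linear sequence: 14 (steps 1–11 and 13–15; step 12 prepares the lactone partner).

The three steps most likely to fail:

Step 8. The 1,2-shift of C5 may lose out to hydride migration from C3 or to proton loss next to the developing cation at C4, or the silyl ether may be cleaved before it can assist. The fallback sets out from 12: fluoride desilylation (Bu4NF buffered with AcOH, THF) gives the trans-epoxy alcohol tert-butyl 2-[(1S,4aS,5R,6S,7R,9aR)-6,7-epoxy-5-hydroxy-6,9a-dimethyl-2-oxodecahydro-1H-benzo[7]annulen-1-yl]acetate F4. This is rearranged as its zinc alkoxide with catalytic ZnBr2 in CH2Cl2, so that a metal alkoxide pushes the migration instead of a strong Lewis acid pulling on a silyl ether. The route is rejoined at 13, which is reduced to 14 as in step 8.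

Step 5. The cuprate may fail to add to the congested β,β-disubstituted enone (enolization or 1,2-addition instead), or the hindered enolate may alkylate slowly or on oxygen. The fallback sets out from 7: a copper-catalysed Grignard addition in the presence of Me3SiCl (CH2=CHCH2CH2MgBr, CuBr·SMe2 cat., Me3SiCl, HMPA, THF, −78 °C) traps the adduct as the trimethylsilyl enol ether {[(3R,4S)-3-(but-3-en-1-yl)-4-[(1R)-1-[(tert-butyldimethylsilyl)oxy]-2-methylprop-2-en-1-yl]-3-methylcyclohex-1-en-1-yl]oxy}trimethylsilane F1, which is isolated. MeLi in THF then gives the copper-free lithium enolate 8, and alkylation and equilibration as in step 5 return to 10.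

Step 6. Ring closure onto the crowded 1,1-disubstituted allylic silyl ether may be slow, so that oligomerization through the butenyl group takes over. The fallback sets out from 10: HF·pyridine removes the silyl group to give the free allylic alcohol tert-butyl 2-[(1S,2R,3S)-2-(but-3-en-1-yl)-3-[(1R)-1-hydroxy-2-methylprop-2-en-1-yl]-2-methyl-6-oxocyclohexyl]acetate F2, a better metathesis partner. Ring closure with the same catalyst gives the cycloheptenol tert-butyl 2-[(1S,4aS,5R,9aR)-5-hydroxy-6,9a-dimethyl-2-oxo-2,3,4,4a,5,8,9,9a-octahydro-1H-benzo[7]annulen-1-yl]acetate F3, and TBSOTf with 2,6-lutidine returns to 11.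

Further compounds
F1 | step 5 | {[(3R,4S)-3-(but-3-en-1-yl)-4-[(1R)-1-[(tert-butyldimethylsilyl)oxy]-2-methylprop-2-en-1-yl]-3-methylcyclohex-1-en-1-yl]oxy}trimethylsilane | C[Si](C)(C)OC1=C[C@](C)(CCC=C)[C@@H]([C@@H](O[Si](C)(C)C(C)(C)C)C(C)=C)CC1
F2 | step 6 | tert-butyl 2-[(1S,2R,3S)-2-(but-3-en-1-yl)-3-[(1R)-1-hydroxy-2-methylprop-2-en-1-yl]-2-methyl-6-oxocyclohexyl]acetate | O=C1CC[C@H]([C@@H](O)C(C)=C)[C@@](C)(CCC=C)[C@@H]1CC(=O)OC(C)(C)C
F3 | step 6 | tert-butyl 2-[(1S,4aS,5R,9aR)-5-hydroxy-6,9a-dimethyl-2-oxo-2,3,4,4a,5,8,9,9a-octahydro-1H-benzo[7]annulen-1-yl]acetate | O=C1CC[C@@H]2[C@@H](O)C(C)=CCC[C@@]2(C)[C@@H]1CC(=O)OC(C)(C)C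
F4 | step 8 | tert-butyl 2-[(1S,4aS,5R,6S,7R,9aR)-6,7-epoxy-5-hydroxy-6,9a-dimethyl-2-oxodecahydro-1H-benzo[7]annulen-1-yl]acetate | O=C1CC[C@@H]2[C@@H](O)[C@]3(C)O[C@@H]3CC[C@@]2(C)[C@@H]1CC(=O)OC(C)(C)C
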